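## Retrosynthetic overview

1. Target ⇒ one-pot union of acetal **15** with dione **3**, then intramolecular de Mayo reaction (enol/butenolide [2+2], retro-aldol); this closes the cyclopentane and then the cyclooctane last.
2. Dione **3** ⇒ directed hydrogenation ⇒ enantioselective hydroxylative dearomatisation of the mirror-symmetric 4,6-dimethylresorcinol (key step; sets the carbinol centre, and through it the CHMe centre).
3. Tetronate **15** ⇒ Ph3P=C=C=O butenolide annulation of a bridged hydroxy lactone ⇒ asymmetric exo Diels–Alder of 3-hydroxy-2-pyrone **7** with (E)-boryl acrolein (second dearomatisation; four stereocentres).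
4. Ring order: cyclohexanedione and, separately, oxabicyclo[2.2.2]octene → butenolide → cyclopentane plus cyclobutane → cyclooctane.

Assumption: **1**, **4**, **5**, **8** and **11** are bought (**4** is otherwise one step from pyruvic acid and acetic anhydride); locants and descriptors of bicyclic intermediates follow 2-oxabicyclo[2.2.2]octane numbering.

## Route

Step 1
Reactants: 1 4,6-dimethylresorcinol
Product: 2 (6S)-quinol (vinylogous acid)
Conditions: C2-symmetric 2-iodo-1,3-bis[1-(mesitylcarbamoyl)ethoxy]benzene (10 mol %; the enantiomer that gives (6S)-2), mCPBA (1.1 equiv), MeCN/H2O 9:1, −20 °C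
Reagents that add atoms: water, O
Why: Proposed new method: the chiral aryl-λ3-iodane formed in situ binds one phenol oxygen and water attacks the methyl-bearing carbon para to it, so the catalyst chooses between the two enantiotopic faces of that carbon and sets the quaternary carbinol while aromaticity and mirror symmetry are lost; the closest known reaction type is catalytic enantioselective hydrative dearomatisation of 4-alkylphenols to p-quinols.

Step 2
Reactants: 2 (6S)-quinol
Product: 3 (4S,6S)-hydroxy dione
Conditions: H2 (1 atm), [Ir(cod)(PCy3)(py)]PF6 (3 mol %), CH2Cl2, 0 °C to 23 °C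
Reagents that add atoms: none
Why: Hydroxyl-directed hydrogenation delivers H2 to the trisubstituted ring alkene from the face of the tertiary OH, so the new C–H is cis to OH and the two methyl groups are cis (6S); the vinylogous acid then rests as the 1,3-dione.

Step 3
Reactants: 4 2-acetoxyacrylic acid; 5 but-2-yne
Product: 6 3-acetoxy-5,6-dimethyl-2-pyrone
Conditions: [RhCl2(C5Me5)]2 (2 mol %), Cu(OAc)2·H2O (10 mol %), air, DMF, 100 °C, sealed tube
Reagents that add atoms: none
Why: Carboxylate-directed vinylic C–H activation, alkyne insertion and C–O reductive elimination (oxidative annulation of acrylic acids with alkynes) build the 2-pyrone with oxygen at C3; no stereocentre is formed.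

Step 4
Reactants: 6 3-acetoxy-5,6-dimethyl-2-pyrone
Product: 7 3-hydroxy-5,6-dimethyl-2-pyrone
Conditions: HCl (0.1 equiv, 1.25 M in MeOH), MeOH, 23 °C
Reagents that add atoms: none
Why: Acid-catalysed transesterification of the enol acetate frees the 3-hydroxyl needed for base catalysis and leaves the pyrone lactone intact.

Step 5
Reactants: 7 3-hydroxy-5,6-dimethyl-2-pyrone; 8 (E)-3-(pinacolboryl)acrolein
Product: 10 cycloadduct dimethyl acetal, via cycloadduct aldehyde 9 (not isolated)
Conditions: cupreidine or cupreine 9-O-(9-phenanthryl) ether (10 mol %; whichever pseudoenantiomer delivers 9 as drawn), EtOAc, −20 °C; then HC(OMe)3, MeOH, PPTS (10 mol %), 23 °C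
Reagents that add atoms: trimethyl orthoformate, COC(OC)OC; methanol, CO
Why: Bifunctional cinchona-base-catalysed Diels–Alder reaction of the 3-oxidopyrone (vinylogous Michael addition, then aldol closure) dearomatises the pyrone, joining the methyl-bearing diene terminus to the boryl carbon and the hydroxyl-bearing terminus to the formyl carbon; the exo mode (CHO syn to the lactone bridge, boron trans through the E alkene) and catalyst face control fix C1, C4, C5 and C6, and acetalisation in the same flask protects the aldehyde.

Step 6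
Reactants: 10 cycloadduct dimethyl acetal; 11 Ph3P=C=C=O
Product: 13 boryl tetronate, via phosphorane ester 12 (not isolated)
Conditions: THF, 60 °C (kept below 80 °C to avoid loss of CO2 from the bridged lactone)
Reagents that add atoms: none
Why: Bestmann–Schobert tetronate synthesis: the tertiary alcohol adds to the ketenylidene ylide and the ester phosphorane undergoes intramolecular Wittig olefination of the lactone carbonyl, giving the 4-alkoxybutenolide with the ether oxygen retained and no stereocentre touched (boron masks the future hydroxyl so only one OH is present).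

Step 7
Reactants: 13 boryl tetronate
Product: 14 hydroxy tetronate
Conditions: H2O2 (30 % aq.), pH 7 phosphate buffer, THF, 0 °C
Reagents that add atoms: hydrogen peroxide, OO
Why: Oxidation of the secondary alkyl boronate proceeds by 1,2-migration with retention, placing the hydroxyl anti to the ether bridge.

Step 8
Reactants: 14 hydroxy tetronate
Product: 15 saturated hydroxy tetronate
Conditions: H2 (1 atm), [Ir(cod)(PCy3)(py)]PF6 (5 mol %), CH2Cl2, 23 °C
Reagents that add atoms: none
Why: Hydroxyl-directed hydrogenation: the secondary OH points over the ring alkene and steers H2 to that face, so the methyl on the reduced carbon ends syn to the ether bridge (7S) and the electron-poor butenolide alkene is left alone.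

Step 9
Reactants: 15 saturated hydroxy tetronate; 3 (4S,6S)-hydroxy dione
Product: 18 CNP0073200.1, via methoxy adduct 16 (not isolated), via cyclobutanol photoadduct 17 (not isolated)
Conditions: 3 (1.0 equiv), PPTS (10 mol %), MeCN/MeOH 4:1, 23 °C; then hν (Hg lamp, Pyrex, λ > 290 nm), 10 °C
Reagents that add atoms: methanol, CO
Why: The dione enol is alkylated by the oxocarbenium ion of the acetal and the adduct undergoes an intramolecular de Mayo reaction (enol–butenolide [2+2] closing the cyclopentane, then retro-aldol opening of the cyclobutanol to the cyclooctane β-keto lactone, as known for 2-alkenyl cyclohexane-1,3-diones); the tether reaches only the butenolide face syn to the side chain (sets the quaternary ether carbon), the CH(OMe) epimers interconvert in acidic methanol and the one with exo methoxy is expected to cyclise, and the ring-fusion CH next to the ketone settles by protonation of the enol.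

## Compound list

1 | 4,6-dimethylbenzene-1,3-diol (4,6-dimethylresorcinol) | Cc1cc(C)c(O)cc1O | starting material
2 | (6S)-3,6-dihydroxy-4,6-dimethylcyclohexa-2,4-dien-1-one | CC1=C[C@](C)(O)C(=O)C=C1O | intermediate
3 | (4S,6S)-4-hydroxy-4,6-dimethylcyclohexane-1,3-dione (methyl groups cis) | O=C1[C@@H](C)C[C@](C)(O)C(=O)C1 | intermediate
4 | 2-acetoxyprop-2-enoic acid | CC(=O)OC(=C)C(=O)O | starting material
5 | but-2-yne | CC#CC | starting material
6 | 5,6-dimethyl-2-oxo-2H-pyran-3-yl acetate | CC(=O)OC1=CC(C)=C(C)OC1=O | intermediate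
7 | 3-hydroxy-5,6-dimethyl-2H-pyran-2-one | CC1=C(C)OC(=O)C(O)=C1 | intermediate
8 | (E)-3-(4,4,5,5-tetramethyl-1,3,2-dioxaborolan-2-yl)prop-2-enal | O=C/C=C/B1OC(C)(C)C(C)(C)O1 | starting material
9 | (1R,4S,5S,6S)-4-hydroxy-1,7-dimethyl-3-oxo-6-(4,4,5,5-tetramethyl-1,3,2-dioxaborolan-2-yl)-2-oxabicyclo[2.2.2]oct-7-ene-5-carbaldehyde (CHO syn to the lactone bridge, boryl trans to CHO) | O=C[C@H]1[C@H](B2OC(C)(C)C(C)(C)O2)[C@@]3(C)OC(=O)[C@]1(O)C=C3C | intermediate
10 | (1R,4S,5S,6S)-5-(dimethoxymethyl)-4-hydroxy-1,7-dimethyl-6-(pinacolboryl)-2-oxabicyclo[2.2.2]oct-7-en-3-one | COC(OC)[C@H]1[C@H](B2OC(C)(C)C(C)(C)O2)[C@@]3(C)OC(=O)[C@]1(O)C=C3C | intermediate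
11 | (triphenylphosphoranylidene)ethenone | O=C=C=P(c1ccccc1)(c1ccccc1)c1ccccc1 | starting material
12 | 2-(triphenyl-λ5-phosphanylidene)acetate ester of the C4 hydroxyl of 10 | COC(OC)[C@H]1[C@H](B2OC(C)(C)C(C)(C)O2)[C@@]3(C)OC(=O)[C@]1(OC(=O)C=P(c4ccccc4)(c4ccccc4)c4ccccc4)C=C3C | intermediate
13 | boryl tetronate: skeleton of 10 with C3 and the C4 oxygen joined through =CH–C(=O)– into a fused 4-alkoxybutenolide; 5-CH(OMe)2 syn to the butenolide, 6-boryl anti; (1R,4S,5S,6S) | COC(OC)[C@H]1[C@H](B2OC(C)(C)C(C)(C)O2)[C@@]3(C)OC4=CC(=O)O[C@@]14C=C3C | intermediate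
14 | hydroxy tetronate: 13 with OH in place of boron (retention); (1S,4S,5S,6S) | COC(OC)[C@H]1[C@H](O)[C@@]3(C)OC4=CC(=O)O[C@@]14C=C3C | intermediate
15 | saturated hydroxy tetronate: 14 with C7–C8 hydrogenated, 7-methyl syn to the ether bridge; (1S,4S,5S,6S,7S) | COC(OC)[C@H]1[C@H](O)[C@@]3(C)OC4=CC(=O)O[C@@]14C[C@@H]3C | intermediate
16 | methoxy adduct: 15 with one acetal OMe replaced by C2 of enolised dione 3; new CH(OMe) centre S | CO[C@H](C5=C(O)[C@@H](C)C[C@](C)(O)C5=O)[C@H]1[C@H](O)[C@@]3(C)OC4=CC(=O)O[C@@]14C[C@@H]3C | intermediate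
17 | cyclobutanol photoadduct of 16 (cis-fused bicyclo[3.2.0]heptane from enol C=C and butenolide C=C; one diastereomer drawn) | CO[C@H]1[C@H]2[C@H](O)[C@@]3(C)O[C@@]45[C@@H]([C@@]6(O)[C@@H](C)C[C@](C)(O)C(=O)[C@@]146)C(=O)O[C@@]25C[C@@H]3C | intermediate
18 | CNP0073200.1 | CO[C@H]1[C@H]2[C@H](O)[C@@]3(C)O[C@@]45/C(=C(/O)[C@@H](C)C[C@](C)(O)C(=O)[C@H]14)C(=O)O[C@@]25C[C@@H]3C | target

## Step count and weak points

Total: 9 steps. Longest linear sequence: 7 steps (steps 3 to 9).

**Step 1 (enantioselectivity on a new substrate class; over-oxidation or dimerisation of the quinol).** The fallback sets out from 1 and comes back at 2. One hydroxyl of 1 is esterified with N-Boc-L-proline (DCC, DMAP) to give 5-hydroxy-2,4-dimethylphenyl N-Boc-L-prolinate F1. PhI(OAc)2 in MeCN/H2O then hydroxylates the methyl-bearing carbon para to the free OH and gives the quinol enol ester F2 as two diastereomers, which are separated (auxiliary-based separation in place of catalyst control). Methanolysis of the (S)-carbinol diastereomer with catalytic K2CO3 in MeOH releases 2.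

**Step 5 (exo and facial selectivity with a hindered, fully substituted diene terminus).** The fallback sets out from 8 and comes back at 9. Compound 8 is isomerised with Ir(ppy)3 under 450 nm light in MeCN to (Z)-3-(pinacolboryl)acrolein F3. The usual endo-selective amine-base cycloaddition with 7 then gives the all-endo cis cycloadduct aldehyde F4. DBU epimerises the formyl-bearing carbon to the trans arrangement, which is 9, and 9 is acetalised to 10 as in step 5.

**Step 9 (which enol reacts, which CH(OMe) epimer cyclises, competing photochemistry).** The stereochemical course at the methoxy carbon is the least secure point of the route: open-transition-state addition to the oxocarbenium ion is expected to favour the wrong epimer, so the outcome relies on equilibration and selective cyclisation. The fallback sets out from 15 and 3 and comes back at 18. Adduct 16 is formed as in step 9 and trapped with CbzCl and Et3N as the bis(benzyl carbonate) F5; this fixes the enol on the less hindered oxygen and lets the CH(OMe) epimers be separated. Irradiation gives the cyclobutane carbonate photoadduct F6. Hydrogenolysis (H2, Pd/C, EtOAc) frees the cyclobutanol under neutral conditions, and it fragments to 18.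

## Further compounds

F1 | step 1 | 5-hydroxy-2,4-dimethylphenyl (2S)-1-(tert-butoxycarbonyl)pyrrolidine-2-carboxylate | Cc1cc(C)c(OC(=O)[C@@H]2CCCN2C(=O)OC(C)(C)C)cc1O
F2 | step 1 | (6S)-6-hydroxy-4,6-dimethyl-3-oxocyclohexa-1,4-dien-1-yl (2S)-1-(tert-butoxycarbonyl)pyrrolidine-2-carboxylate | CC1=C[C@](C)(O)C(OC(=O)[C@@H]2CCCN2C(=O)OC(C)(C)C)=CC1=O
F3 | step 5 | (Z)-3-(4,4,5,5-tetramethyl-1,3,2-dioxaborolan-2-yl)prop-2-enal | O=C/C=C\B1OC(C)(C)C(C)(C)O1
F4 | step 5 | (1R,4S,5R,6S)-4-hydroxy-1,7-dimethyl-3-oxo-6-(pinacolboryl)-2-oxabicyclo[2.2.2]oct-7-ene-5-carbaldehyde | O=C[C@@H]1[C@H](B2OC(C)(C)C(C)(C)O2)[C@@]3(C)OC(=O)[C@]1(O)C=C3C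
F5 | step 9 | bis(benzyl carbonate) of 16 (enol oxygen and secondary hydroxyl) | CO[C@H](C5=C(OC(=O)OCc6ccccc6)[C@@H](C)C[C@](C)(O)C5=O)[C@H]1[C@H](OC(=O)OCc6ccccc6)[C@@]3(C)OC4=CC(=O)O[C@@]14C[C@@H]3C
F6 | step 9 | cyclobutane bis(benzyl carbonate) photoadduct | CO[C@H]1[C@H]2[C@H](OC(=O)OCc7ccccc7)[C@@]3(C)O[C@@]45[C@@H]([C@@]6(OC(=O)OCc7ccccc7)[C@@H](C)C[C@](C)(O)C(=O)[C@@]146)C(=O)O[C@@]25C[C@@H]3C
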